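## Structural features

Veramycin A has two flat end groups: a 3-ethyl-4-hydroxy-2H-pyran-2-one (O1, C2–C6, a vinylogous acid) and a 1,2,4-trisubstituted benzene (C1''–C6'') carrying an (E)-3-hydroxyprop-1-enyl group on C2'' and a methyl group on C4''. Pyranone C6 and arene C1'' are joined by the chain C2'–C3'–C4' of a pentan-2-yl unit. This chain bears CH3 (C1'), OH and CH3 (C5') on three contiguous stereocentres, (2'S,3'R,4'S), all syn in the zigzag drawing. The fragile groups are the acidic pyranone and the cinnamyl-type allylic alcohol (both attacked by hydrogenation catalysts, the alcohol also by strong acid), the C3' hydroxyl β to the pyranone (retro-aldol and dehydration at the open-chain stage), and C2'–H, which is epimerisable while C6 is still a ketone. The real difficulty is the triad: neither outer stereocentre carries a heteroatom, and C4' is benzylic. In an open chain, hydride delivery to a C3' ketone would have to oppose the Felkin preference on both sides, and a (Z)-enolate aldol would have to pair with an α-aryl aldehyde in its disfavoured Felkin mode. The key step exploits the fact that C1' and C5' are 1,5-related methyl carbons on either side of C3'. Joined through sulfur, they make C2', C3', C4' the ring atoms C3, C4, C5 of a thian-4-one, where the all-syn triad is the all-cis pattern and both outer centres are α to the C4 ketone and therefore mobile. With pyranone C6 held at the ester oxidation level, C2' is the α-carbon of a cyclic β-keto ester. The route in one sentence: a dynamic kinetic transfer hydrogenation of a stereochemically mobile 5-aryl-4-oxothiane-3-carboxylate fixes all three stereocentres at once, and hydrogenolysis of the two C–S bonds then turns the ring CH2 groups into the two C-methyl groups.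

## Logic of the disconnections

16 ⇒ 15 ⇒ 14. The two O–Si bonds and the O1–C2 acyl–oxygen bond of the pyranone are cut. The acidic, reducible heterocycle is best made last from an open 3,5-dioxo ester, and both alcohols can be unmasked together. The gain is an acyclic precursor with ordinary 1,3-dicarbonyl polarity. The forward lactonisation must not epimerise the carbon α to the C5 ketone of 14, and the two silyl ethers must leave under one mild set of conditions.

14 ⇒ 12 + 13. The bond between the C4 methylene and the C5 ketone carbon of 14 (pyranone C5–C6) is cut. This separates the achiral four-carbon unit 13 from the stereotriad. The forward step is a γ-acylation of a dianion by a hindered, α-branched acyl donor, which must add without enolising that donor.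

12 ⇒ 11 ⇒ 10 ⇒ 8 + 9. After two functional-group changes at the carboxyl and the carbinol, the C2''–vinyl bond is cut. The alkene cannot survive nickel, so it must enter after the sulfur is gone, and 9 brings the (E)-geometry and the protected primary alcohol ready-made. The forward coupling must work at an aryl C–O electrophile flanked by a branched alkyl group, which means a phenol has to be carried through the early steps.

8 ⇒ 7 ⇒ 6. After the phenol is revealed, the two C-methyl carbons are reconnected through sulfur (forward: both C–S bonds and the O–benzyl bond are hydrogenolysed). This converts the open all-syn triad into an all-cis trisubstituted six-membered ring, so the stereochemical problem becomes a conformational one. The forward hydrogenolysis must leave the carbinol and the ester untouched, which is why alkene and pyranone come later.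

6 ⇒ 5 (key). The C4–H bond of the ring carbinol is removed to give the ketone. Both neighbours become α-carbons and lose their configuration, so all three stereocentres are erased in one retrosynthetic stroke and 5 needs no stereocontrol in its preparation. The forward reduction must pick one of eight possible stereoisomers, and epimerisation at both α-carbons must keep pace with it.

5 ⇒ 4 ⇒ 2 + 3. The C3–CO2Me bond and then the bond from the ring to arene C1'' are cut. This reduces the key substrate to the cheap cyclic ketone 3 and the aryl bromide 2. The forward steps are a mono-α-arylation of a sulfur-containing ketone and a carboxylation that ends on the ring carbon remote from the aryl group.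

2 ⇒ 1. The O–benzyl bond is cut. The protecting group must survive base, palladium and the hydrogen-transfer catalyst and fall off during the nickel step.

## Other disconnections considered

Alternative 1: cut C2'–C3' as an auxiliary-controlled aldol, the first plan that comes to mind. The forward key step would be the boron-mediated syn-aldol of a propionyl oxazolidinone with (2S)-2-(2-bromo-4-methylphenyl)propanal A1 to give imide A2, followed by dianion acylation, lactonisation and a cross-coupling at the bromide. The chosen plan is preferred for three reasons. A1 has to be made enantioenriched in separate steps and, as an α-aryl aldehyde, is prone to racemise under the amine and boron triflate conditions. The all-syn array requires the (Z)-enolate to add in the Felkin sense, the pairing disfavoured by a syn-pentane interaction, so the auxiliary must overrule the aldehyde. The stereocentres are set in two separate events with a stoichiometric auxiliary, whereas the chosen plan sets all three in one catalytic event from a substrate with no fixed stereocentre.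

Alternative 2: cut C2'–C3' with the heterocycle intact. The forward key step would be deprotonation of 3,6-diethyl-4-methoxy-2H-pyran-2-one A3 at the C6 ethyl group and addition of the vinylogous enolate to A1, giving A4. This is the shortest plan on paper. However, the planar, delocalised dienolate carries no stereochemical information. Two new centres would form relative to a labile third one, and the basic dienolate would be expected to racemise A1. The O-methyl group of A4 would then have to be removed next to a β-hydroxyl group. The stereochemical problem would be left unsolved.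

Alternative 3: cut C4'–C1'' as a stereoconvergent arylation. The forward key step would be a nickel/bis(oxazoline)-catalysed coupling of the epimeric α-bromo ketones A5 with 2-methoxy-4-methylphenylmagnesium bromide to give the α-aryl ketone A6. This is stereoconvergent in spirit but fixes only one centre. The C3' ketone of A6 would then have to be reduced against the Felkin preference of both flanking centres to reach the all-syn triad. The C2' centre of A5 and A6 is α to the ketone and exposed to a basic Grignard reagent. The primary carbon would still need oxidation before the pyranone could be built, so the route is also longer. In the chosen plan the same reduction is steered to the all-cis isomer by the ring.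

Key step: step 4

Assumption: the route is written for the catalyst enantiomer that delivers hydride to the carbonyl face giving the (3S,4R,5S) isomer, with the ester-bearing flank playing the role of the π-substituted flank of an aryl ketone.

## Steps

Step 1
Reactants: 1 2-bromo-5-methylphenol
Product: 2 2-(benzyloxy)-1-bromo-4-methylbenzene
Conditions: BnBr, K2CO3, DMF, 60 °C
Reagents that add atoms: benzyl bromide, BrCc1ccccc1
Why: Williamson ether synthesis on the phenoxide; the benzyl ether should withstand the basic and reductive steps 2–4 and is removed without an extra step in step 5.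

Step 2
Reactants: 2 2-(benzyloxy)-1-bromo-4-methylbenzene; 3 thian-4-one (tetrahydro-4H-thiopyran-4-one)
Product: 4 3-[2-(benzyloxy)-4-methylphenyl]thian-4-one (racemic)
Conditions: Pd(OAc)2 (2 mol%), 2-dicyclohexylphosphino-2'-methylbiphenyl (4 mol%), NaOtBu, toluene, 70 °C; 3 in twofold excess
Reagents that add atoms: none
Why: Buchwald–Hartwig-type α-arylation of a cyclic ketone: oxidative addition of 2 to zerovalent palladium, enolate binding and C–C reductive elimination. The product rests as its aryl-conjugated enolate, which is too hindered to be arylated again, and its configuration is irrelevant because the centre is mobile until step 4.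

Step 3
Reactants: 4 3-[2-(benzyloxy)-4-methylphenyl]thian-4-one
Product: 5 methyl 5-[2-(benzyloxy)-4-methylphenyl]-4-oxothiane-3-carboxylate (racemic at C5; keto–enol and cis/trans mixture at C3)
Conditions: NaH, (MeO)2CO, THF, reflux; AcOH quench
Reagents that add atoms: dimethyl carbonate, COC(=O)OC
Why: Claisen-type C-methoxycarbonylation under equilibrating conditions. Acylation at the aryl-bearing carbon would give a non-enolisable keto ester that reverts by retro-Claisen cleavage, so the material should drain into the enolate of 5, the only product with an acidic C3–H.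

Step 4
Reactants: 5 methyl 5-[2-(benzyloxy)-4-methylphenyl]-4-oxothiane-3-carboxylate
Product: 6 methyl (3S,4R,5S)-5-[2-(benzyloxy)-4-methylphenyl]-4-hydroxythiane-3-carboxylate (all-cis)
Conditions: RuCl(TsDPEN)(p-cymene) (2 mol%; ligand enantiomer chosen for the drawn configuration of 6), HCO2H/Et3N (1:2.5), DMF, 40 °C
Reagents that add atoms: none
Why: Noyori–Ikariya asymmetric transfer hydrogenation run as a dynamic kinetic resolution: the 16-electron ruthenium amide takes up hydride and proton from formate with loss of CO2, and the Ru–H/N–H pair passes both to the C4 carbonyl of the keto tautomer through a six-membered outer-sphere transition state; no ring is closed. The closest known reactions are the cis-selective dynamic transfer hydrogenation of cyclic 2-alkoxycarbonyl ketones and the cis-selective dynamic reduction of 2-arylcycloalkanones. C3 equilibrates through the enol of the β-keto ester and C5 through amine-mediated enolisation of the α-aryl ketone, so all four stereoisomers of 5 interconvert. The diequatorial cis-keto form is the most populated keto isomer and offers an unhindered equatorial trajectory, so hydride should enter there and leave the carbinol oxygen axial, cis to both neighbours (C4 set by ring conformation). The catalyst decides which enantiomer of the cis-ketone is reduced, and with it the absolute configuration at C3, C4 and C5 together, by telling the ester-bearing flank of the carbonyl from the aryl-bearing flank. The step needs cis,cis diastereoselection (secured by the chair), enantiomer discrimination (ester versus aryl recognition by the chiral Ru–H/N–H pocket) and epimerisation at C5 faster than reduction of the mismatched isomers (amine-rich medium, mild heating). Once reduced, C4 and C5 are no longer mobile and the product leaves the equilibrium as one isomer.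

Step 5
Reactants: 6 methyl (3S,4R,5S)-5-[2-(benzyloxy)-4-methylphenyl]-4-hydroxythiane-3-carboxylate
Product: 7 methyl (2S,3R,4S)-3-hydroxy-4-(2-hydroxy-4-methylphenyl)-2-methylpentanoate
Conditions: Raney Ni (W-2, washed neutral), H2 (1 atm), MeOH, 50 °C
Reagents that add atoms: none
Why: Raney nickel desulfurisation replaces both C–S bonds by C–H without touching ring atoms C3, C4 and C5, so ring C2 and C6 become the two C-methyl groups and the all-cis ring becomes the all-syn chain. The same catalyst hydrogenolyses the aryl benzyl ether to the phenol.

Step 6
Reactants: 7 methyl (2S,3R,4S)-3-hydroxy-4-(2-hydroxy-4-methylphenyl)-2-methylpentanoate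
Product: 8 methyl (2S,3R,4S)-3-hydroxy-2-methyl-4-{4-methyl-2-[(trifluoromethanesulfonyl)oxy]phenyl}pentanoate
Conditions: PhNTf2, Et3N, DMAP (cat.), CH2Cl2, 0 °C to rt
Reagents that add atoms: N-phenylbis(trifluoromethanesulfonimide), O=S(=O)(N(c1ccccc1)S(=O)(=O)C(F)(F)F)C(F)(F)F
Why: O-sulfonylation of the phenoxide with a mild triflyl donor, which should not react with the hindered secondary alcohol.

Step 7
Reactants: 8 methyl (2S,3R,4S)-3-hydroxy-2-methyl-4-{4-methyl-2-[(trifluoromethanesulfonyl)oxy]phenyl}pentanoate; 9 (E)-tert-butyldimethyl{[3-(4,4,5,5-tetramethyl-1,3,2-dioxaborolan-2-yl)prop-2-en-1-yl]oxy}silane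
Product: 10 methyl (2S,3R,4S)-4-{2-[(1E)-3-(tert-butyldimethylsilyloxy)prop-1-en-1-yl]-4-methylphenyl}-3-hydroxy-2-methylpentanoate
Conditions: Pd(OAc)2 (3 mol%), SPhos (6 mol%), K3PO4, THF/H2O (10:1), 50 °C
Reagents that add atoms: none
Why: Suzuki–Miyaura coupling of an aryl triflate with an (E)-alkenylboronate; transmetalation and reductive elimination retain the alkene geometry of 9, and the bulky electron-rich phosphine is chosen for the ortho-branched triflate.

Step 8
Reactants: 10 methyl (2S,3R,4S)-4-{2-[(1E)-3-(tert-butyldimethylsilyloxy)prop-1-en-1-yl]-4-methylphenyl}-3-hydroxy-2-methylpentanoate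
Product: 11 (2S,3R,4S)-4-{2-[(1E)-3-(tert-butyldimethylsilyloxy)prop-1-en-1-yl]-4-methylphenyl}-3-hydroxy-N-methoxy-N,2-dimethylpentanamide
Conditions: MeNH(OMe)·HCl, iPrMgCl, THF, −20 to 0 °C
Reagents that add atoms: N,O-dimethylhydroxylamine hydrochloride, CNOC.Cl
Why: Aminolysis of the methyl ester by the chloromagnesium amide of N,O-dimethylhydroxylamine (Weinreb amide formation); the C3 magnesium alkoxide forms first and is stable to retro-aldol cleavage at this temperature, and C2 is not enolised.

Step 9
Reactants: 11 (2S,3R,4S)-4-{2-[(1E)-3-(tert-butyldimethylsilyloxy)prop-1-en-1-yl]-4-methylphenyl}-3-hydroxy-N-methoxy-N,2-dimethylpentanamide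
Product: 12 (2S,3R,4S)-4-{2-[(1E)-3-(tert-butyldimethylsilyloxy)prop-1-en-1-yl]-4-methylphenyl}-N-methoxy-N,2-dimethyl-3-(triethylsilyloxy)pentanamide
Conditions: TESOTf, 2,6-lutidine, CH2Cl2, −78 to 0 °C
Reagents that add atoms: triethylsilyl trifluoromethanesulfonate, CC[Si](CC)(CC)OS(=O)(=O)C(F)(F)F
Why: Silylation of a hindered secondary alcohol with a silyl triflate; the ether blocks retro-aldol cleavage, hemiketal formation and β-elimination in steps 10 and 11.

Step 10
Reactants: 12 (2S,3R,4S)-4-{2-[(1E)-3-(tert-butyldimethylsilyloxy)prop-1-en-1-yl]-4-methylphenyl}-N-methoxy-N,2-dimethyl-3-(triethylsilyloxy)pentanamide; 13 ethyl 2-ethyl-3-oxobutanoate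
Product: 14 ethyl (6S,7R,8S)-8-{2-[(1E)-3-(tert-butyldimethylsilyloxy)prop-1-en-1-yl]-4-methylphenyl}-2-ethyl-6-methyl-3,5-dioxo-7-(triethylsilyloxy)nonanoate (C2 epimers, keto–enol tautomers)
Conditions: 13 (3 equiv), LiN(iPr)2 (6.3 equiv), THF, −78 to 0 °C; then 12, −78 to 0 °C; AcOH quench
Reagents that add atoms: none
Why: γ-Acylation of the acetoacetate dianion by a Weinreb amide (Claisen-type condensation): the terminal carbanion adds, and the N-methoxy chelate holds the tetrahedral intermediate until the quench, so no second addition occurs. The ethyl-bearing C2 forms as a mixture that becomes sp2 in step 11.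

Step 11
Reactants: 14 ethyl (6S,7R,8S)-8-{2-[(1E)-3-(tert-butyldimethylsilyloxy)prop-1-en-1-yl]-4-methylphenyl}-2-ethyl-6-methyl-3,5-dioxo-7-(triethylsilyloxy)nonanoate
Product: 15 6-[(2S,3R,4S)-4-{2-[(1E)-3-(tert-butyldimethylsilyloxy)prop-1-en-1-yl]-4-methylphenyl}-3-(triethylsilyloxy)pentan-2-yl]-3-ethyl-4-hydroxy-2H-pyran-2-one
Conditions: DBU, toluene, 60 °C
Reagents that add atoms: none
Why: Base-mediated lactonisation of a 3,5-dioxo ester: the C5 enolate oxygen attacks the ester carbonyl (6-exo-trig), ethanol leaves and tautomerisation gives the 4-hydroxy-2-pyranone. The 1,3-dicarbonyl unit rests as its C4 enolate, which should keep the adjacent C6–H (the future C2') from being removed.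

Step 12
Reactants: 15 6-[(2S,3R,4S)-4-{2-[(1E)-3-(tert-butyldimethylsilyloxy)prop-1-en-1-yl]-4-methylphenyl}-3-(triethylsilyloxy)pentan-2-yl]-3-ethyl-4-hydroxy-2H-pyran-2-one
Product: 16 veramycin A, 3-ethyl-4-hydroxy-6-[(2S,3R,4S)-3-hydroxy-4-{2-[(1E)-3-hydroxyprop-1-en-1-yl]-4-methylphenyl}pentan-2-yl]-2H-pyran-2-one
Conditions: HF·pyridine, pyridine, THF, 0 °C to rt
Reagents that add atoms: none
Why: Fluoride-mediated cleavage of both silyl ethers under buffered, weakly acidic conditions that should neither ionise the cinnamyl alcohol nor affect the pyranone; no stereocentre is touched.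

## Compound list

1 | 2-bromo-5-methylphenol | Cc1ccc(Br)c(O)c1 | starting material
2 | 2-(benzyloxy)-1-bromo-4-methylbenzene | Cc1ccc(Br)c(OCc2ccccc2)c1 | intermediate
3 | thian-4-one (tetrahydro-4H-thiopyran-4-one) | O=C1CCSCC1 | starting material
4 | 3-[2-(benzyloxy)-4-methylphenyl]thian-4-one (racemic) | O=C1CCSCC1c1ccc(C)cc1OCc1ccccc1 | intermediate
5 | methyl 5-[2-(benzyloxy)-4-methylphenyl]-4-oxothiane-3-carboxylate (stereoisomer and tautomer mixture) | COC(=O)C1CSCC(c2ccc(C)cc2OCc2ccccc2)C1=O | intermediate
6 | methyl (3S,4R,5S)-5-[2-(benzyloxy)-4-methylphenyl]-4-hydroxythiane-3-carboxylate | S1C[C@H](C(=O)OC)[C@H](O)[C@H](c2ccc(C)cc2OCc2ccccc2)C1 | intermediate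
7 | methyl (2S,3R,4S)-3-hydroxy-4-(2-hydroxy-4-methylphenyl)-2-methylpentanoate | COC(=O)[C@@H](C)[C@H](O)[C@@H](C)c1ccc(C)cc1O | intermediate
8 | methyl (2S,3R,4S)-3-hydroxy-2-methyl-4-{4-methyl-2-[(trifluoromethanesulfonyl)oxy]phenyl}pentanoate | COC(=O)[C@@H](C)[C@H](O)[C@@H](C)c1ccc(C)cc1OS(=O)(=O)C(F)(F)F | intermediate
9 | (E)-tert-butyldimethyl{[3-(4,4,5,5-tetramethyl-1,3,2-dioxaborolan-2-yl)prop-2-en-1-yl]oxy}silane | CC(C)(C)[Si](C)(C)OC/C=C/B1OC(C)(C)C(C)(C)O1 | starting material
10 | methyl (2S,3R,4S)-4-{2-[(1E)-3-(tert-butyldimethylsilyloxy)prop-1-en-1-yl]-4-methylphenyl}-3-hydroxy-2-methylpentanoate | COC(=O)[C@@H](C)[C@H](O)[C@@H](C)c1ccc(C)cc1/C=C/CO[Si](C)(C)C(C)(C)C | intermediate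
11 | (2S,3R,4S)-4-{2-[(1E)-3-(tert-butyldimethylsilyloxy)prop-1-en-1-yl]-4-methylphenyl}-3-hydroxy-N-methoxy-N,2-dimethylpentanamide | CON(C)C(=O)[C@@H](C)[C@H](O)[C@@H](C)c1ccc(C)cc1/C=C/CO[Si](C)(C)C(C)(C)C | intermediate
12 | (2S,3R,4S)-4-{2-[(1E)-3-(tert-butyldimethylsilyloxy)prop-1-en-1-yl]-4-methylphenyl}-N-methoxy-N,2-dimethyl-3-(triethylsilyloxy)pentanamide | CON(C)C(=O)[C@@H](C)[C@H](O[Si](CC)(CC)CC)[C@@H](C)c1ccc(C)cc1/C=C/CO[Si](C)(C)C(C)(C)C | intermediate
13 | ethyl 2-ethyl-3-oxobutanoate | CCOC(=O)C(CC)C(C)=O | starting material
14 | ethyl (6S,7R,8S)-8-{2-[(1E)-3-(tert-butyldimethylsilyloxy)prop-1-en-1-yl]-4-methylphenyl}-2-ethyl-6-methyl-3,5-dioxo-7-(triethylsilyloxy)nonanoate (C2 epimers) | CCOC(=O)C(CC)C(=O)CC(=O)[C@@H](C)[C@H](O[Si](CC)(CC)CC)[C@@H](C)c1ccc(C)cc1/C=C/CO[Si](C)(C)C(C)(C)C | intermediate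
15 | 6-[(2S,3R,4S)-4-{2-[(1E)-3-(tert-butyldimethylsilyloxy)prop-1-en-1-yl]-4-methylphenyl}-3-(triethylsilyloxy)pentan-2-yl]-3-ethyl-4-hydroxy-2H-pyran-2-one | CCc1c(O)cc([C@@H](C)[C@H](O[Si](CC)(CC)CC)[C@@H](C)c2ccc(C)cc2/C=C/CO[Si](C)(C)C(C)(C)C)oc1=O | intermediate
16 | veramycin A | CCc1c(O)cc([C@@H](C)[C@H](O)[C@@H](C)c2ccc(C)cc2/C=C/CO)oc1=O | target

## Step count and risks

Total step count: 12. Longest linear sequence: 12 steps, from 1 to 16; compounds 3, 9 and 13 enter as purchased building blocks.

Step 4 (key step). The most likely failure is epimerisation at C5 that is too slow relative to hydride transfer. The α-aryl C–H of a dialkyl-type ketone is only weakly acidic, and the ortho-benzyloxy group twists the ring out of conjugation with the enolate. The reduction would then become a kinetic resolution. Lesser risks are weak discrimination between the two flanks of the carbonyl and slowing of the catalyst by sulfur coordination. Fallback (sets out from 5, returns to 6): the dynamic element is given up. The same hydrogen transfer is run as a classical kinetic resolution in the acidic 5:2 HCO2H/Et3N mixture and stopped near half conversion. Compound 6 is separated from the unreacted slow enantiomer, methyl (5R)-5-[2-(benzyloxy)-4-methylphenyl]-4-oxothiane-3-carboxylate F1. F1 is racemised in a separate flask with DBU in toluene back to 5 and resubmitted.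

Step 2. The most likely failure is deactivation of the catalyst by sulfur: base-induced retro-thia-Michael opening of the ketone enolate would free a thiolate that binds palladium or enters C–S coupling. Diarylation is a lesser risk. Fallback (sets out from 2, returns to 5, and so also bypasses 4 and step 3): the ring is built around the aryl group without palladium. Magnesium insertion into 2 (Mg, THF) and acylation with dimethyl oxalate at −78 °C would give methyl 2-[2-(benzyloxy)-4-methylphenyl]-2-oxoacetate F2. Wittig methylenation with Ph3P=CH2 would give methyl 2-[2-(benzyloxy)-4-methylphenyl]prop-2-enoate F3. Thia-Michael addition of methyl 3-sulfanylpropanoate (cat. NaOMe, MeOH) would give methyl 2-[2-(benzyloxy)-4-methylphenyl]-3-[(3-methoxy-3-oxopropyl)sulfanyl]propanoate F4. Dieckmann condensation of F4 (NaOMe, THF, reflux) should close to 5, because only the ring closure that leaves an acidic C3–H survives under equilibrating conditions.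

Step 5. The most likely failures are incomplete hydrogenolysis of the O-benzyl group while the C–S bonds are already cleaved, and nickel-mediated dehydrogenation and rehydrogenation at the carbinol, which would scramble C3 of the chain. Retro-aldol cleavage on residual base is a further possibility. Fallback (sets out from 6, returns to 7): the two hydrogenolyses are decoupled and given different metals. Raney Ni deactivated by boiling in acetone, used in EtOH at 25 °C without a hydrogen atmosphere, should cleave only the C–S bonds and give methyl (2S,3R,4S)-4-[2-(benzyloxy)-4-methylphenyl]-3-hydroxy-2-methylpentanoate F5. The benzyl ether of F5 is then removed with H2 over Pd/C in EtOAc to give 7.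

Step 10. The most likely failure is that the basic dianion deprotonates instead of adding to the hindered carbonyl. Enolisation at C2 of the amide would lead to epimerisation or β-elimination of the silyloxy group, and attack on the N-methoxy group would lead to loss of formaldehyde. Fallback (sets out from 12, returns to 14): the electrophile is changed to the less hindered, more reactive aldehyde. Reduction of 12 with iBu2AlH in THF at −78 °C would give (2S,3R,4S)-4-{2-[(1E)-3-(tert-butyldimethylsilyloxy)prop-1-en-1-yl]-4-methylphenyl}-2-methyl-3-(triethylsilyloxy)pentanal F6. Aldol addition of the same dianion of 13 to F6 at −78 °C would give ethyl (6R,7R,8S)-8-{2-[(1E)-3-(tert-butyldimethylsilyloxy)prop-1-en-1-yl]-4-methylphenyl}-2-ethyl-5-hydroxy-6-methyl-3-oxo-7-(triethylsilyloxy)nonanoate F7 as a mixture at C2 and C5. Oxidation of the C5 carbinol of F7 with Dess–Martin periodinane returns 14.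

## Further compounds

F1 | step 4 | methyl (5R)-5-[2-(benzyloxy)-4-methylphenyl]-4-oxothiane-3-carboxylate | COC(=O)C1CSC[C@H](c2ccc(C)cc2OCc2ccccc2)C1=O
F2 | step 2 | methyl 2-[2-(benzyloxy)-4-methylphenyl]-2-oxoacetate | COC(=O)C(=O)c1ccc(C)cc1OCc1ccccc1
F3 | step 2 | methyl 2-[2-(benzyloxy)-4-methylphenyl]prop-2-enoate | COC(=O)C(=C)c1ccc(C)cc1OCc1ccccc1
F4 | step 2 | methyl 2-[2-(benzyloxy)-4-methylphenyl]-3-[(3-methoxy-3-oxopropyl)sulfanyl]propanoate | COC(=O)CCSCC(C(=O)OC)c1ccc(C)cc1OCc1ccccc1
F5 | step 5 | methyl (2S,3R,4S)-4-[2-(benzyloxy)-4-methylphenyl]-3-hydroxy-2-methylpentanoate | COC(=O)[C@@H](C)[C@H](O)[C@@H](C)c1ccc(C)cc1OCc1ccccc1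
F6 | step 10 | (2S,3R,4S)-4-{2-[(1E)-3-(tert-butyldimethylsilyloxy)prop-1-en-1-yl]-4-methylphenyl}-2-methyl-3-(triethylsilyloxy)pentanal | O=C[C@@H](C)[C@H](O[Si](CC)(CC)CC)[C@@H](C)c1ccc(C)cc1/C=C/CO[Si](C)(C)C(C)(C)C
F7 | step 10 | ethyl (6R,7R,8S)-8-{2-[(1E)-3-(tert-butyldimethylsilyloxy)prop-1-en-1-yl]-4-methylphenyl}-2-ethyl-5-hydroxy-6-methyl-3-oxo-7-(triethylsilyloxy)nonanoate (mixture at C2 and C5) | CCOC(=O)C(CC)C(=O)CC(O)[C@@H](C)[C@H](O[Si](CC)(CC)CC)[C@@H](C)c1ccc(C)cc1/C=C/CO[Si](C)(C)C(C)(C)C
A1 | alternative 1 | (2S)-2-(2-bromo-4-methylphenyl)propanal | O=C[C@@H](C)c1ccc(C)cc1Br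
A2 | alternative 1 | (4S)-4-benzyl-3-[(2S,3R,4S)-4-(2-bromo-4-methylphenyl)-3-hydroxy-2-methylpentanoyl]-1,3-oxazolidin-2-one | O=C1OC[C@H](Cc2ccccc2)N1C(=O)[C@@H](C)[C@H](O)[C@@H](C)c1ccc(C)cc1Br
A3 | alternative 2 | 3,6-diethyl-4-methoxy-2H-pyran-2-one | CCc1cc(OC)c(CC)c(=O)o1
A4 | alternative 2 | 6-[(2S,3R,4S)-4-(2-bromo-4-methylphenyl)-3-hydroxypentan-2-yl]-3-ethyl-4-methoxy-2H-pyran-2-one | CCc1c(OC)cc([C@@H](C)[C@H](O)[C@@H](C)c2ccc(C)cc2Br)oc1=O
A5 | alternative 3 | (2R)-4-bromo-1-[(tert-butyldimethylsilyl)oxy]-2-methylpentan-3-one (both C4 epimers) | CC(Br)C(=O)[C@H](C)CO[Si](C)(C)C(C)(C)C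
A6 | alternative 3 | (2R,4S)-1-[(tert-butyldimethylsilyl)oxy]-4-(2-methoxy-4-methylphenyl)-2-methylpentan-3-one | C[C@@H](c1ccc(C)cc1OC)C(=O)[C@H](C)CO[Si](C)(C)C(C)(C)C
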